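A direct plan would build the biphenyl first: Miyaura borylation of one bromodimethoxybenzaldehyde and Suzuki coupling with its isomer would give dialdehyde A1. A twofold Wittig reaction with a carboxyl-bearing ylide and hydrogenation would give diacid A2, a twofold insertion of 3-methoxybenzyne into the acids would give bis-ketone A3, and BBr3 would finish. Its weakest steps would be:
- the twofold aryne insertion: a fluoride reaction at 125 °C that must find the right orientation and win acyl transfer over protonation twice on the most advanced intermediate, whose phenoxide products can be arylated again;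
- the borylation and cross-coupling of two differently brominated rings: two steps spent on a bond between two identical halves, after which every step must succeed twice in one molecule;
- the phosphonium salt, twofold olefination and hydrogenation: three operations that add only two saturated chains.

**Plan of the new route**
The target is a dehydrodimer. Its aryl–aryl bond joins two identical C21 halves, from the carbon ortho to a hydroxyl and meta to the chain in catechol ring A to the carbon para to a hydroxyl and ortho to the chain in catechol ring B. Rings C and D are the 2,6-dihydroxyphenyl ketones.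
The retrosynthesis cuts the aryl–aryl bond first, then in the monomer the chain bond C8–C9 beside the guaiacol ring (cross-metathesis) and the chain bond C1–C2 beside the ketone (hydroacylation).
All benzene rings are bought. The acylresorcinol ring is joined to the chain first, the guaiacol ring second, and the biphenyl arises last by anodic homocoupling of the 4-alkylguaiacol monomer, whose site preference (ortho to OH in one partner, para to OMe in the other) gives the unsymmetrical linkage.
No aryne, no ylide and no halogen or boron on the biaryl partners occur, and only the deprotection is run on the dimer.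

Key step: step 5

Remarks on the chemistry:
- The target has no stereocentre. The biaryl axis carries only one hydroxyl and one alkyl group in its ortho positions and is taken as freely rotating.
- Commercial isoeugenol is an E/Z mixture; the geometry is irrelevant because the alkene is hydrogenated.

Step 1
Reactants: 1 2,6-dihydroxybenzaldehyde; 2 octa-1,7-diene
Product: 3 1-(2,6-dihydroxyphenyl)non-8-en-1-one
Conditions: [Rh(cod)OMe]2 (2 mol %), BINOL-derived phosphoramidite ligand (8 mol %), K3PO4 (10 mol %), octa-1,7-diene in fivefold excess, 2-MeTHF, 70 °C; unreacted diene distilled off and reused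
Reagents that add atoms: none
Why: Rhodium-catalysed intermolecular alkene hydroacylation of a salicylaldehyde, a one-to-one addition in which the phenoxide binds monovalent rhodium, oxidative addition of the formyl C–H bond gives a chelated acyl hydride of trivalent rhodium that resists decarbonylation, and the bulky phosphoramidite steers alkene insertion and reductive elimination to the linear ketone, while the excess of the remote, non-chelating diene should keep the reaction at one of its two alkenes.

Step 2
Reactants: 3 1-(2,6-dihydroxyphenyl)non-8-en-1-one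
Product: 4 2-(non-8-enoyl)-1,3-phenylene diacetate
Conditions: Ac2O (3 equiv), pyridine (4 equiv), DMAP (5 mol %), CH2Cl2, 0 °C to rt
Reagents that add atoms: acetic anhydride, CC(=O)OC(C)=O
Why: DMAP-catalysed acetylation of both hydrogen-bonded phenols, which turns the electron-rich acylresorcinol ring into an ester-deactivated ring that should be neither oxidized nor nucleophilic in step 5, under conditions too mild for Baker–Venkataraman acyl migration.

Step 3
Reactants: 4 2-(non-8-enoyl)-1,3-phenylene diacetate; 5 isoeugenol
Product: 6 2-[(E)-9-(4-hydroxy-3-methoxyphenyl)non-8-enoyl]-1,3-phenylene diacetate (E major, E/Z mixture acceptable)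
Conditions: second-generation Hoveyda–Grubbs catalyst (3 mol %), 1,4-benzoquinone (10 mol %), isoeugenol in threefold excess, CH2Cl2, 40 °C, slow argon purge
Reagents that add atoms: none
Why: Olefin cross-metathesis of a terminal alkene with a propenylarene, driven by loss of propene, in which the free phenol and the aryl esters are tolerated by the ruthenium carbene, the excess of the slowly homodimerizing isoeugenol favours the cross product, and the benzoquinone additive should suppress the double-bond migration that would shorten the chain.

Step 4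
Reactants: 6 2-[(E)-9-(4-hydroxy-3-methoxyphenyl)non-8-enoyl]-1,3-phenylene diacetate
Product: 7 2-[9-(4-hydroxy-3-methoxyphenyl)nonanoyl]-1,3-phenylene diacetate
Conditions: H2 (1 atm), 10% Pd/C, EtOAc, rt
Reagents that add atoms: none
Why: Heterogeneous catalytic hydrogenation should saturate the styrene-type alkene of either geometry and leave the hindered, twisted aryl ketone and the aryl acetates untouched in a non-nucleophilic solvent.

Step 5
Reactants: 7 2-[9-(4-hydroxy-3-methoxyphenyl)nonanoyl]-1,3-phenylene diacetate (two molecules)
Product: 9 9,9'-(2',5-dihydroxy-3',4-dimethoxybiphenyl-2,5'-diyl)bis[1-(2,6-diacetoxyphenyl)nonan-1-one], via phenoxyl radical 8 (not isolated)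
Conditions: undivided cell, boron-doped diamond anode and cathode, 7 (0.2 M) in 1,1,1,3,3,3-hexafluoropropan-2-ol, methyltributylammonium methyl sulfate (0.1 M), 50 °C, constant current 5 mA cm−2, 1.0 F per mol of 7; unreacted 7 recovered
Reagents that add atoms: none
Why: Anodic dehydrogenative phenol coupling, in which the guaiacol, the only group of 7 oxidized at this potential, loses one electron and a proton at the anode to give the solvated phenoxyl radical 8, whose carbon ortho to oxygen (C5 of the aryl group, the para carbon being blocked by the chain) bonds to C6 of a second molecule of 7, the carbon para to its methoxy group and ortho to its chain, before a second electron transfer and loss of a proton restore both arenes and the cathode turns the released protons into H2. The closest known reaction type is the anodic homocoupling of 4-alkylguaiacols such as 4-methylguaiacol on boron-doped diamond in this fluorinated alcohol, which gives the unsymmetrical 2,3'-biphenol of this very pattern instead of the symmetrical 2,2'-biphenol formed by chemical oxidants. No ring is closed and no stereocentre is formed, since the new axis carries only one hydroxyl and one alkyl group in its ortho positions. The step needs site selectivity, which the guaiacol itself secures (hydrogen bonding of the solvent to the phenol oxygen leaves the methoxy group as the director in the nucleophilic partner), and chemoselectivity, which the diacetate secures, because the acylresorcinol ring is neither oxidizable nor nucleophilic as its diester. Over-oxidation of the more electron-rich biphenol should be held back by stopping at 1.0 F per mol, by recycling recovered 7 and by the solvation of the product in the fluorinated alcohol.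

Step 6
Reactants: 9 9,9'-(2',5-dihydroxy-3',4-dimethoxybiphenyl-2,5'-diyl)bis[1-(2,6-diacetoxyphenyl)nonan-1-one]
Product: 11 9,9'-(2',3',4,5-tetrahydroxybiphenyl-2,5'-diyl)bis[1-(2,6-dihydroxyphenyl)nonan-1-one], via tetraacetate bis-catechol 10 (not isolated)
Conditions: BBr3 (10 equiv), CH2Cl2, −78 °C to rt, argon; then MeOH, 0 to 40 °C; evaporation from MeOH
Reagents that add atoms: none
Why: Lewis-acid ether cleavage followed by acid transesterification, in which BBr3 binds the two guaiacol oxygens and bromide removes both methyl groups by SN2, and the methanol quench turns the boron residues into B(OMe)3 and HBr, whose methanolic solution should transesterify the four ketone-activated aryl acetates, so that all eight phenols are released under acidic, non-oxidizing conditions in which the bis-catechol is stable.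

**Compound list**
1 | 2,6-dihydroxybenzaldehyde | O=Cc1c(O)cccc1O | starting material
2 | octa-1,7-diene | C=CCCCCC=C | starting material
3 | 1-(2,6-dihydroxyphenyl)non-8-en-1-one | C=CCCCCCCC(=O)c1c(O)cccc1O | intermediate
4 | 2-(non-8-enoyl)-1,3-phenylene diacetate | C=CCCCCCCC(=O)c1c(OC(C)=O)cccc1OC(C)=O | intermediate
5 | isoeugenol, 2-methoxy-4-(prop-1-enyl)phenol (E shown) | C/C=C/c1ccc(O)c(OC)c1 | starting material
6 | 2-[(E)-9-(4-hydroxy-3-methoxyphenyl)non-8-enoyl]-1,3-phenylene diacetate | CC(=O)Oc1cccc(OC(C)=O)c1C(=O)CCCCCC/C=C/c1ccc(O)c(OC)c1 | intermediate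
7 | 2-[9-(4-hydroxy-3-methoxyphenyl)nonanoyl]-1,3-phenylene diacetate | CC(=O)Oc1cccc(OC(C)=O)c1C(=O)CCCCCCCCc1ccc(O)c(OC)c1 | intermediate
8 | phenoxyl radical of 7 (formed at the anode) | CC(=O)Oc1cccc(OC(C)=O)c1C(=O)CCCCCCCCc1ccc([O])c(OC)c1 | intermediate
9 | 9,9'-(2',5-dihydroxy-3',4-dimethoxybiphenyl-2,5'-diyl)bis[1-(2,6-diacetoxyphenyl)nonan-1-one] | O=C(CCCCCCCCc1cc(OC)c(O)c(-c2cc(O)c(OC)cc2CCCCCCCCC(=O)c2c(OC(C)=O)cccc2OC(C)=O)c1)c1c(OC(C)=O)cccc1OC(C)=O | intermediate
10 | 9,9'-(2',3',4,5-tetrahydroxybiphenyl-2,5'-diyl)bis[1-(2,6-diacetoxyphenyl)nonan-1-one] (formed in the flask) | O=C(CCCCCCCCc1cc(O)c(O)c(-c2cc(O)c(O)cc2CCCCCCCCC(=O)c2c(OC(C)=O)cccc2OC(C)=O)c1)c1c(OC(C)=O)cccc1OC(C)=O | intermediate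
11 | 9,9'-(2',3',4,5-tetrahydroxybiphenyl-2,5'-diyl)bis[1-(2,6-dihydroxyphenyl)nonan-1-one] | O=C(CCCCCCCCc1cc(O)c(O)c(-c2cc(O)c(O)cc2CCCCCCCCC(=O)c2c(O)cccc2O)c1)c1c(O)cccc1O | target

Total step count: 6. Longest linear sequence: 6 steps (1 → 3 → 4 → 6 → 7 → 9 → 11).

**Steps most likely to fail**

Step 5 (anodic homocoupling). The coupling may pair the wrong sites (symmetrical ortho–ortho or C–O coupling), or the biphenol may be oxidized further to oligomers. The fallback sets out from 7 and comes back to the route at 11. One portion of 7 would be brominated ortho to the free hydroxyl (NBS, MeCN, 0 °C) to give 2-[9-(3-bromo-4-hydroxy-5-methoxyphenyl)nonanoyl]-1,3-phenylene diacetate F1. A second portion would be acetylated (Ac2O, pyridine) to the triacetate 2-[9-(4-acetoxy-3-methoxyphenyl)nonanoyl]-1,3-phenylene diacetate F2, which would be brominated para to the methoxy group (Br2, NaOAc, AcOH) to give 2-[9-(4-acetoxy-2-bromo-5-methoxyphenyl)nonanoyl]-1,3-phenylene diacetate F3. F3 would be borylated (bis(pinacolato)diboron, Pd(dppf)Cl2, KOAc, 1,4-dioxane, 90 °C) to the pinacol boronate F4. Suzuki–Miyaura coupling of F1 with F4 (Pd(OAc)2, SPhos, K3PO4, toluene with a little water, 60 °C) would give the 5-O-acetate of 9, the pentaacetate biaryl F5; any acetate lost here would not matter. F5 would give 11 under the conditions of step 6.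

Step 1 (hydroacylation). The linear selectivity may erode, a rhodium hydride may move the spare terminal double bond, or the diene may react twice. The fallback sets out from 1 and comes back at 3. Protection of 1 with chloromethyl methyl ether and iPr2NEt would give 2,6-bis(methoxymethoxy)benzaldehyde F6. Addition of oct-7-enylmagnesium bromide (THF, 0 °C) would give racemic 1-[2,6-bis(methoxymethoxy)phenyl]non-8-en-1-ol F7, and Dess–Martin oxidation would give 1-[2,6-bis(methoxymethoxy)phenyl]non-8-en-1-one F8. HCl in MeOH at 40 °C would then release 3.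

Step 3 (cross-metathesis). Double-bond migration before metathesis would give a product one carbon short that is hard to separate, and homodimerization would lower conversion. The fallback sets out from 3 and comes back at 7, so that no alkene has to be moved or reduced. Hydroboration of 3 with 9-BBN (3.3 equiv, THF, rt), then B-alkyl Suzuki–Miyaura coupling with 1-(benzyloxy)-4-bromo-2-methoxybenzene (Pd(dppf)Cl2, K3PO4, DMF/H2O, 60 °C), would give 9-[4-(benzyloxy)-3-methoxyphenyl]-1-(2,6-dihydroxyphenyl)nonan-1-one F9. Acetylation as in step 2 would give 2-[9-[4-(benzyloxy)-3-methoxyphenyl]nonanoyl]-1,3-phenylene diacetate F10, and hydrogenolysis of the benzyl ether (H2, 10% Pd/C, EtOAc) would give 7.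

**Further compounds**
F1 | step 5 | 2-[9-(3-bromo-4-hydroxy-5-methoxyphenyl)nonanoyl]-1,3-phenylene diacetate | CC(=O)Oc1cccc(OC(C)=O)c1C(=O)CCCCCCCCc1cc(Br)c(O)c(OC)c1
F2 | step 5 | 2-[9-(4-acetoxy-3-methoxyphenyl)nonanoyl]-1,3-phenylene diacetate | CC(=O)Oc1cccc(OC(C)=O)c1C(=O)CCCCCCCCc1ccc(OC(C)=O)c(OC)c1
F3 | step 5 | 2-[9-(4-acetoxy-2-bromo-5-methoxyphenyl)nonanoyl]-1,3-phenylene diacetate | CC(=O)Oc1cccc(OC(C)=O)c1C(=O)CCCCCCCCc1cc(OC)c(OC(C)=O)cc1Br
F4 | step 5 | 2-[9-[4-acetoxy-5-methoxy-2-(4,4,5,5-tetramethyl-1,3,2-dioxaborolan-2-yl)phenyl]nonanoyl]-1,3-phenylene diacetate | CC(=O)Oc1cccc(OC(C)=O)c1C(=O)CCCCCCCCc1cc(OC)c(OC(C)=O)cc1B1OC(C)(C)C(C)(C)O1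
F5 | step 5 | 9,9'-(5-acetoxy-2'-hydroxy-3',4-dimethoxybiphenyl-2,5'-diyl)bis[1-(2,6-diacetoxyphenyl)nonan-1-one] | O=C(CCCCCCCCc1cc(OC)c(O)c(-c2cc(OC(C)=O)c(OC)cc2CCCCCCCCC(=O)c2c(OC(C)=O)cccc2OC(C)=O)c1)c1c(OC(C)=O)cccc1OC(C)=O
F6 | step 1 | 2,6-bis(methoxymethoxy)benzaldehyde | COCOc1cccc(OCOC)c1C=O
F7 | step 1 | 1-[2,6-bis(methoxymethoxy)phenyl]non-8-en-1-ol (racemic) | C=CCCCCCCC(O)c1c(OCOC)cccc1OCOC
F8 | step 1 | 1-[2,6-bis(methoxymethoxy)phenyl]non-8-en-1-one | C=CCCCCCCC(=O)c1c(OCOC)cccc1OCOC
F9 | step 3 | 9-[4-(benzyloxy)-3-methoxyphenyl]-1-(2,6-dihydroxyphenyl)nonan-1-one | COc1cc(CCCCCCCCC(=O)c2c(O)cccc2O)ccc1OCc1ccccc1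
F10 | step 3 | 2-[9-[4-(benzyloxy)-3-methoxyphenyl]nonanoyl]-1,3-phenylene diacetate | COc1cc(CCCCCCCCC(=O)c2c(OC(C)=O)cccc2OC(C)=O)ccc1OCc1ccccc1
A1 | direct plan | 2',3',4,5-tetramethoxybiphenyl-2,5'-dicarbaldehyde | COc1cc(C=O)cc(-c2cc(OC)c(OC)cc2C=O)c1OC
A2 | direct plan | 9,9'-(2',3',4,5-tetramethoxybiphenyl-2,5'-diyl)dinonanoic acid | OC(=O)CCCCCCCCc1cc(OC)c(OC)c(-c2cc(OC)c(OC)cc2CCCCCCCCC(=O)O)c1
A3 | direct plan | 9,9'-(2',3',4,5-tetramethoxybiphenyl-2,5'-diyl)bis[1-(2-hydroxy-6-methoxyphenyl)nonan-1-one] | O=C(CCCCCCCCc1cc(OC)c(OC)c(-c2cc(OC)c(OC)cc2CCCCCCCCC(=O)c2c(O)cccc2OC)c1)c1c(O)cccc1OC
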